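**Retrosynthetic overview**

1. Locants: ring A (3-hydroxy-4-methoxyphenyl) sits on C7, ring B (4-hydroxy-3-methoxyphenyl) on C7′; C8 and C8′ are the two methines (both R), C9 and C9′ the benzoyloxymethyl carbons. The strategy rests on C8 and C8′ each being a CH with three carbon arms (an ArCH2, a CH2O and the other methine), so each can be the carbon of CH2Cl2 set between boron, a migrating group and a Grignard carbon.
2. Target ⇐ hydrogenolysis of two ArO–Bn ethers ⇐ double benzoylation ⇐ (8R,8′R)-1,4-diol ⇐ joint oxidation of C9–B and C9′–Si ⇐ CH2 insertion into C8–B.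
3. C8 (key step): C8–C8′ and C7–C8 from LiCHCl2 insertion into the C8′–B bond of an (S,S)-diol boronate, then displacement by the ring-A benzyl Grignard reagent.
4. C8′: C7′–C8′ and C8′–C9′ in the same way from the ring-B benzylboronate, LiCHCl2 and (iPrO)Me2SiCH2MgCl as the masked hydroxymethyl arm.
5. No ring is formed anywhere; rings A and B are bought as O-benzylisovanillin and O-benzylvanillin.

Key step: step 7

Assumption: the known sense of induction of C2-symmetric diol boronates with LiCHCl2 is taken as (S,S)-diol → (1R)-1-chloroalkyl boronate (priority Cl > C > B); if these substrates followed the opposite sense, the (R,R)-diol would be used in the same sequence.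

Remark: (dichloromethyl)lithium is a short-lived reagent, made afresh from dichloromethane 8 and n-BuLi at −100 °C in each of the two homologations and consumed at once.

**Route**

Step 1
Reactants: 1 4-benzyloxy-3-methoxybenzaldehyde
Product: 2 4-benzyloxy-3-methoxybenzyl alcohol
Conditions: NaBH4, MeOH/THF, 0 °C → rt
Reagents that add atoms: none
Why: Borohydride reduction of an aryl aldehyde, to which the aryl benzyl ether is inert.

Step 2
Reactants: 2 4-benzyloxy-3-methoxybenzyl alcohol
Product: 3 4-benzyloxy-3-methoxybenzyl chloride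
Conditions: SOCl2, cat. DMF, toluene, 0 °C → rt; concentrated, filtered through basic alumina, used at once
Reagents that add atoms: thionyl chloride O=S(Cl)Cl
Why: Chlorodehydroxylation through the chlorosulfite, which is fast for an electron-rich benzylic alcohol and leaves the aryl ethers untouched.

Step 3
Reactants: 3 4-benzyloxy-3-methoxybenzyl chloride; 4 (1S,2S)-1,2-dicyclohexylethane-1,2-diol
Product: 7 (4S,5S)-2-(4-benzyloxy-3-methoxybenzyl)-4,5-dicyclohexyl-1,3,2-dioxaborolane, via (4-benzyloxy-3-methoxybenzyl)magnesium chloride 5 (not isolated), via (4-benzyloxy-3-methoxybenzyl)boronic acid 6 (not isolated)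
Conditions: Mg, THF, 0 °C (dilute, slow addition); B(OMe)3, −78 °C → rt; 1 M HCl, Et2O extract used directly; then 4, MgSO4, Et2O, rt
Reagents that add atoms: trimethyl borate COB(OC)OC
Why: Grignard borylation followed by boronic ester condensation with the diol, in which cold dilute Grignard formation limits Wurtz coupling and the diol stereocentres are not involved.

Step 4
Reactants: 7 (4S,5S)-2-(4-benzyloxy-3-methoxybenzyl)-4,5-dicyclohexyl-1,3,2-dioxaborolane; 8 dichloromethane; 9 (chloromethyl)isopropoxydimethylsilane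
Product: 12 (4S,5S)-2-[(2S)-1-(4-benzyloxy-3-methoxyphenyl)-3-(isopropoxydimethylsilyl)propan-2-yl]-4,5-dicyclohexyl-1,3,2-dioxaborolane, via ring-B α-chloro boronate 10 (not isolated), via (isopropoxydimethylsilyl)methylmagnesium chloride 11 (not isolated)
Conditions: 8, n-BuLi, THF, −100 °C (LiCHCl2); 7; ZnCl2, −100 °C → rt; then 11 (from 9, Mg, THF, reflux then rt), −78 °C → rt; purified on Et3N-deactivated silica
Reagents that add atoms: none
Why: Matteson homologation in which (dichloromethyl)lithium adds to boron, the ZnCl2-promoted 1,2-shift of the ring-B benzyl group expels the chloride selected by the (S,S)-diol to give the (1R)-chloride 10, and the ate complex formed with 11 rearranges with inversion, so that C8′ is set as S by reagent control.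

Step 5
Reactants: 13 3-benzyloxy-4-methoxybenzaldehyde
Product: 14 3-benzyloxy-4-methoxybenzyl alcohol
Conditions: NaBH4, MeOH/THF, 0 °C → rt
Reagents that add atoms: none
Why: Borohydride reduction of an aryl aldehyde, as in step 1.

Step 6
Reactants: 14 3-benzyloxy-4-methoxybenzyl alcohol
Product: 15 3-benzyloxy-4-methoxybenzyl chloride
Conditions: SOCl2, cat. DMF, toluene, 0 °C → rt; concentrated, filtered through basic alumina, used at once
Reagents that add atoms: thionyl chloride O=S(Cl)Cl
Why: Chlorodehydroxylation through the chlorosulfite, as in step 2.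

Step 7
Reactants: 12 (4S,5S)-2-[(2S)-1-(4-benzyloxy-3-methoxyphenyl)-3-(isopropoxydimethylsilyl)propan-2-yl]-4,5-dicyclohexyl-1,3,2-dioxaborolane; 8 dichloromethane; 15 3-benzyloxy-4-methoxybenzyl chloride
Product: 18 (4S,5S)-2-[(2R,3R)-1-(3-benzyloxy-4-methoxyphenyl)-3-(4-benzyloxy-3-methoxybenzyl)-4-(isopropoxydimethylsilyl)butan-2-yl]-4,5-dicyclohexyl-1,3,2-dioxaborolane, via C8 α-chloro boronate 16 (not isolated), via (3-benzyloxy-4-methoxybenzyl)magnesium chloride 17 (not isolated)
Conditions: 8, n-BuLi, THF, −100 °C (LiCHCl2); 12; ZnCl2, −100 °C → rt; then 17 (excess, from 15, Mg, THF, 0 °C), −78 °C → rt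
Reagents that add atoms: none
Why: (Dichloromethyl)lithium adds to the boron of 12, and on warming with ZnCl2 the C8′ carbon shifts from boron to the dichloromethyl carbon with retention at C8′ and loss of one chloride, forming the C8–C8′ bond in the (1R)-chloride 16. Grignard reagent 17 then forms a second ate complex, whose benzyl group migrates anti to the remaining chloride with inversion at C8, forming the C7–C8 bond of 18. The closest known reaction type is the Matteson homologation of chiral diol boronic esters with Grignard displacement, as run in successive rounds for adjacent stereocentres; no ring is closed. The C8 configuration (R in 18) is set by the (S,S)-diol on boron, which decides which of the two diastereotopic chlorides leaves, and this reagent control is expected to override the neighbouring C8′ centre. The step needs clean chloride selection without epimerisation of 16 by free chloride, which ZnCl2 secures by binding chloride and speeding the shift, and carbon rather than oxygen migration in the second ate complex, which the good migrating ability of benzyl favours. The Si–OiPr group and the aryl benzyl ethers should be inert at these temperatures.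

Step 8
Reactants: 18 (4S,5S)-2-[(2R,3R)-1-(3-benzyloxy-4-methoxyphenyl)-3-(4-benzyloxy-3-methoxybenzyl)-4-(isopropoxydimethylsilyl)butan-2-yl]-4,5-dicyclohexyl-1,3,2-dioxaborolane
Product: 19 (4S,5S)-2-[(2R,3R)-2-(3-benzyloxy-4-methoxybenzyl)-3-(4-benzyloxy-3-methoxybenzyl)-4-(isopropoxydimethylsilyl)butyl]-4,5-dicyclohexyl-1,3,2-dioxaborolane
Conditions: ClCH2I, n-BuLi (added last), THF, −78 °C → rt
Reagents that add atoms: chloroiodomethane ClCI
Why: Matteson CH2 insertion with chloromethyllithium made in the presence of the boronate, in which the ate complex rearranges on warming with migration of C8 with retention, so the C8 configuration is carried unchanged into the new C8–C9 bond.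

Step 9
Reactants: 19 (4S,5S)-2-[(2R,3R)-2-(3-benzyloxy-4-methoxybenzyl)-3-(4-benzyloxy-3-methoxybenzyl)-4-(isopropoxydimethylsilyl)butyl]-4,5-dicyclohexyl-1,3,2-dioxaborolane
Product: 20 (2R,3R)-2-(3-benzyloxy-4-methoxybenzyl)-3-(4-benzyloxy-3-methoxybenzyl)butane-1,4-diol
Conditions: 30% H2O2, KF, KHCO3, THF/MeOH (1:1), rt → 45 °C
Reagents that add atoms: hydrogen peroxide OO
Why: Tamao–Fleming oxidation of the alkoxysilane together with peroxide oxidation of the boronate, both carbon-to-oxygen shifts taking place at CH2 carbons so that neither stereocentre is touched.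

Step 10
Reactants: 20 (2R,3R)-2-(3-benzyloxy-4-methoxybenzyl)-3-(4-benzyloxy-3-methoxybenzyl)butane-1,4-diol
Product: 21 (2R,3R)-2-(3-benzyloxy-4-methoxybenzyl)-3-(4-benzyloxy-3-methoxybenzyl)butane-1,4-diyl dibenzoate
Conditions: BzCl, DMAP (cat.), pyridine, 0 °C → rt
Reagents that add atoms: benzoyl chloride O=C(Cl)c1ccccc1
Why: DMAP-catalysed acylation of two unhindered primary alcohols, with both phenols still masked as benzyl ethers.

Step 11
Reactants: 21 (2R,3R)-2-(3-benzyloxy-4-methoxybenzyl)-3-(4-benzyloxy-3-methoxybenzyl)butane-1,4-diyl dibenzoate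
Product: 22 (2R,3R)-2-(3-hydroxy-4-methoxybenzyl)-3-(4-hydroxy-3-methoxybenzyl)butane-1,4-diyl dibenzoate (CNP0306197.1)
Conditions: H2 (1 atm), 10% Pd/C, EtOAc/EtOH, rt
Reagents that add atoms: none
Why: Catalytic hydrogenolysis of the two aryl benzyl ethers, under which the benzoates on non-benzylic primary carbons and the C7 and C7′ carbon–carbon bonds should persist, so the stereocentres are unaffected.

**Compound list**

1 | 4-benzyloxy-3-methoxybenzaldehyde | COc1cc(C=O)ccc1OCc1ccccc1 | starting material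
2 | 4-benzyloxy-3-methoxybenzyl alcohol | COc1cc(CO)ccc1OCc1ccccc1 | intermediate
3 | 4-benzyloxy-3-methoxybenzyl chloride | COc1cc(CCl)ccc1OCc1ccccc1 | intermediate
4 | (1S,2S)-1,2-dicyclohexylethane-1,2-diol | O[C@@H](C1CCCCC1)[C@@H](O)C1CCCCC1 | starting material
5 | (4-benzyloxy-3-methoxybenzyl)magnesium chloride | COc1cc(C[Mg]Cl)ccc1OCc1ccccc1 | intermediate
6 | (4-benzyloxy-3-methoxybenzyl)boronic acid | COc1cc(CB(O)O)ccc1OCc1ccccc1 | intermediate
7 | (4S,5S)-2-(4-benzyloxy-3-methoxybenzyl)-4,5-dicyclohexyl-1,3,2-dioxaborolane | O1[C@@H](C2CCCCC2)[C@H](C2CCCCC2)OB1Cc1ccc(OCc2ccccc2)c(OC)c1 | intermediate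
8 | dichloromethane | ClCCl | starting material
9 | (chloromethyl)isopropoxydimethylsilane | CC(C)O[Si](C)(C)CCl | starting material
10 | (4S,5S)-2-[(1R)-2-(4-benzyloxy-3-methoxyphenyl)-1-chloroethyl]-4,5-dicyclohexyl-1,3,2-dioxaborolane | O1[C@@H](C2CCCCC2)[C@H](C2CCCCC2)OB1[C@@H](Cl)Cc1ccc(OCc2ccccc2)c(OC)c1 | intermediate
11 | (isopropoxydimethylsilyl)methylmagnesium chloride | CC(C)O[Si](C)(C)C[Mg]Cl | intermediate
12 | (4S,5S)-2-[(2S)-1-(4-benzyloxy-3-methoxyphenyl)-3-(isopropoxydimethylsilyl)propan-2-yl]-4,5-dicyclohexyl-1,3,2-dioxaborolane | O1[C@@H](C2CCCCC2)[C@H](C2CCCCC2)OB1[C@H](C[Si](C)(C)OC(C)C)Cc1ccc(OCc2ccccc2)c(OC)c1 | intermediate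
13 | 3-benzyloxy-4-methoxybenzaldehyde | COc1ccc(C=O)cc1OCc1ccccc1 | starting material
14 | 3-benzyloxy-4-methoxybenzyl alcohol | COc1ccc(CO)cc1OCc1ccccc1 | intermediate
15 | 3-benzyloxy-4-methoxybenzyl chloride | COc1ccc(CCl)cc1OCc1ccccc1 | intermediate
16 | (4S,5S)-2-[(1R,2S)-3-(4-benzyloxy-3-methoxyphenyl)-1-chloro-2-[(isopropoxydimethylsilyl)methyl]propyl]-4,5-dicyclohexyl-1,3,2-dioxaborolane | O1[C@@H](C2CCCCC2)[C@H](C2CCCCC2)OB1[C@@H](Cl)[C@H](C[Si](C)(C)OC(C)C)Cc1ccc(OCc2ccccc2)c(OC)c1 | intermediate
17 | (3-benzyloxy-4-methoxybenzyl)magnesium chloride | COc1ccc(C[Mg]Cl)cc1OCc1ccccc1 | intermediate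
18 | (4S,5S)-2-[(2R,3R)-1-(3-benzyloxy-4-methoxyphenyl)-3-(4-benzyloxy-3-methoxybenzyl)-4-(isopropoxydimethylsilyl)butan-2-yl]-4,5-dicyclohexyl-1,3,2-dioxaborolane | O1[C@@H](C2CCCCC2)[C@H](C2CCCCC2)OB1[C@H](Cc1ccc(OC)c(OCc2ccccc2)c1)[C@H](C[Si](C)(C)OC(C)C)Cc1ccc(OCc2ccccc2)c(OC)c1 | intermediate
19 | (4S,5S)-2-[(2R,3R)-2-(3-benzyloxy-4-methoxybenzyl)-3-(4-benzyloxy-3-methoxybenzyl)-4-(isopropoxydimethylsilyl)butyl]-4,5-dicyclohexyl-1,3,2-dioxaborolane | O1[C@@H](C2CCCCC2)[C@H](C2CCCCC2)OB1C[C@H](Cc1ccc(OC)c(OCc2ccccc2)c1)[C@H](C[Si](C)(C)OC(C)C)Cc1ccc(OCc2ccccc2)c(OC)c1 | intermediate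
20 | (2R,3R)-2-(3-benzyloxy-4-methoxybenzyl)-3-(4-benzyloxy-3-methoxybenzyl)butane-1,4-diol | OC[C@H](Cc1ccc(OC)c(OCc2ccccc2)c1)[C@H](CO)Cc1ccc(OCc2ccccc2)c(OC)c1 | intermediate
21 | (2R,3R)-2-(3-benzyloxy-4-methoxybenzyl)-3-(4-benzyloxy-3-methoxybenzyl)butane-1,4-diyl dibenzoate | O=C(OC[C@H](Cc1ccc(OC)c(OCc2ccccc2)c1)[C@H](COC(=O)c1ccccc1)Cc1ccc(OCc2ccccc2)c(OC)c1)c1ccccc1 | intermediate
22 | (2R,3R)-2-(3-hydroxy-4-methoxybenzyl)-3-(4-hydroxy-3-methoxybenzyl)butane-1,4-diyl dibenzoate | COc1ccc(C[C@@H](COC(=O)c2ccccc2)[C@H](COC(=O)c2ccccc2)Cc2ccc(O)c(OC)c2)cc1O | target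

**Step count and risks**

Total step count: 11. Longest linear sequence: 9 steps (steps 1–4 and 7–11, from aldehyde 1).

Steps most likely to fail:

1. Step 7. Ate-complex formation and the carbon shift may be slow at the hindered, β-branched C8′–B centre. Formation of 17 may be eroded by Wurtz coupling, and chloride-induced epimerisation of 16 could lower the selectivity at C8. Fallback: sparteine-mediated lithiation–borylation, which sets out from 13 and 12 and comes back at 18. Aldehyde 13 would be methylenated (Ph3PCH3Br, KOtBu, THF) to 3-benzyloxy-4-methoxystyrene F1. Hydroboration–oxidation (9-BBN, then NaOH/H2O2) would give 2-(3-benzyloxy-4-methoxyphenyl)ethanol F2, and carbamoylation (iPr2NCOCl, Et3N) would give 2-(3-benzyloxy-4-methoxyphenyl)ethyl N,N-diisopropylcarbamate F3. Deprotonation with s-BuLi/(−)-sparteine in Et2O at −78 °C should give (1S)-1-lithio-2-(3-benzyloxy-4-methoxyphenyl)ethyl N,N-diisopropylcarbamate F4. Addition of 12 forms the ate complex with retention, and warming with MgBr2·OEt2 should trigger the shift of C8′ with inversion and loss of the carbamate, giving 18. The C8 configuration is then fixed by the sparteine-controlled deprotonation and no benzylic Grignard reagent is needed.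

2. Step 8. Chloromethyllithium may decompose faster than it is captured by the hindered boron of 18, leaving the conversion incomplete. Fallback: two-stage homologation that sets out from 18 and comes back at 19. The longer-lived (dichloromethyl)lithium (from 8 and n-BuLi, −100 °C, then ZnCl2) would be inserted to give (4S,5S)-2-[(1R,2R,3R)-2-(3-benzyloxy-4-methoxybenzyl)-3-(4-benzyloxy-3-methoxybenzyl)-1-chloro-4-(isopropoxydimethylsilyl)butyl]-4,5-dicyclohexyl-1,3,2-dioxaborolane F5. Its chloride would then be replaced by hydride through a borate 1,2-hydride shift with KHB(OiPr)3 in THF, which erases the temporary CHCl centre and gives 19.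

3. Step 3. Wurtz homocoupling during formation of the electron-rich benzylic Grignard reagent 5, and air oxidation or protodeboronation of boronic acid 6, may drain material. Fallback: aryl-to-benzyl homologation that sets out from diol 4 and comes back at 7. Commercial 4-benzyloxy-3-methoxyphenylboronic acid F6 would be condensed with 4 (MgSO4, Et2O) to (4S,5S)-2-(4-benzyloxy-3-methoxyphenyl)-4,5-dicyclohexyl-1,3,2-dioxaborolane F7. One-carbon insertion with ClCH2I/n-BuLi (THF, −78 °C → rt), with migration of the aryl group, would then give 7 without any benzylic organomagnesium species.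

**Further compounds**

F1 | step 7 | 3-benzyloxy-4-methoxystyrene | COc1ccc(C=C)cc1OCc1ccccc1
F2 | step 7 | 2-(3-benzyloxy-4-methoxyphenyl)ethanol | COc1ccc(CCO)cc1OCc1ccccc1
F3 | step 7 | 2-(3-benzyloxy-4-methoxyphenyl)ethyl N,N-diisopropylcarbamate | COc1ccc(CCOC(=O)N(C(C)C)C(C)C)cc1OCc1ccccc1
F4 | step 7 | (1S)-1-lithio-2-(3-benzyloxy-4-methoxyphenyl)ethyl N,N-diisopropylcarbamate | COc1ccc(C[C@H]([Li])OC(=O)N(C(C)C)C(C)C)cc1OCc1ccccc1
F5 | step 8 | (4S,5S)-2-[(1R,2R,3R)-2-(3-benzyloxy-4-methoxybenzyl)-3-(4-benzyloxy-3-methoxybenzyl)-1-chloro-4-(isopropoxydimethylsilyl)butyl]-4,5-dicyclohexyl-1,3,2-dioxaborolane | O1[C@@H](C2CCCCC2)[C@H](C2CCCCC2)OB1[C@@H](Cl)[C@H](Cc1ccc(OC)c(OCc2ccccc2)c1)[C@H](C[Si](C)(C)OC(C)C)Cc1ccc(OCc2ccccc2)c(OC)c1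
F6 | step 3 | 4-benzyloxy-3-methoxyphenylboronic acid | COc1cc(B(O)O)ccc1OCc1ccccc1
F7 | step 3 | (4S,5S)-2-(4-benzyloxy-3-methoxyphenyl)-4,5-dicyclohexyl-1,3,2-dioxaborolane | O1[C@@H](C2CCCCC2)[C@H](C2CCCCC2)OB1c1ccc(OCc2ccccc2)c(OC)c1
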